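I had 3 questions for one flask, and two earlier runs to answer them with.

common to all: substrate 0.050 M; free catalyst 2 mol%; second catalyst 0.13 mol%

| charge | reagent | remark | time |
|---|---|---|---|
| north-west | 0.75 equiv | run made earlier |  |
| south | 3 equiv | run made earlier |  |
| flask | 1.50 equiv |  | 80 min |

| run | time / min | side product / % | target / % |
|---|---|---|---|
| north-west | 15.0 | 35 | 0 |
| north-west | 30.0 | 60 | 2 |
| north-west | 40.0 | 75 | 2 |
| north-west | 60.0 | 96 | 1 |
| north-west | 80.0 | 95 | 4 |
| north-west | 90.0 | 95 | 4 |
| south | 15.0 | 82 | 17 |
| south | 30.0 | 83 | 17 |
| south | 40.0 | 83 | 16 |
| south | 60.0 | 82 | 18 |
| south | 80.0 | 84 | 16 |
| south | 90.0 | 83 | 16 |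

(readings scatter by 1.5 percentage points)

- percent here means substrate units held: one side product counts as two
- the earlier runs were read with a standard deviation of 1.5 percentage points

- share of side product in side product plus target at 40 s
- share of side product in side product plus target at 80 min
- which of side product and target there is more of at 80 min

The side product holds two substrate units, and I took it to hold one reagent as well. In the north-west run it read 75 % at 40.0 min. So 37.5 % of the substrate charge in reagent was spent, which is half of the 0.75 equiv. I therefore set 40.0 min as the reagent half-life: the time in which a flask with these charges of substrate and both catalysts spends half its reagent while substrate lasts. This treats the loss as pseudo-first-order, with rate proportional to [reagent]. It gave 34.3 % side product at 15.0 min, and the reading was 35 %. Where side product forms, substrate calls for about half an equivalent of reagent, so the south run should take about 10.5 min. It already read 82 % and 17 % at 15.0 min.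

Now the flask in slow motion. At 40 s the reagent half-life leaves 98.9 % of the reagent. In the north-west run target read 2 % beside 60 % side product at 30.0 min. So I took target to come first, with substrate + target → side product as the fast step. The early share should then stand below the end share, though no reading gave me a number for it. In the middle, target should be used as fast as it is made. The flask should reach its end near 23.4 min. After that the split should hold, as in the south run, where target read 17 % first and 16 % at 90.0 min. The reagent charge of the flask is twice that of north-west and half that of south. So I took the geometric mean of their 4 % and 16 % target, 8.00 %. That puts the side product share at 92.0 %, with side product ahead.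

The forecast gave 92 % (82 % to 99 %) at 40 s and 91 % (85 % to 96 %) at 80 min, with side product ahead, noting that “the north-west run hints that target lags”, and its early share stood above its end share, where I put mine below.

The flask gave 78.9 % at 40 s and 90.5 % at 80 min, with side product ahead.

    second catalyst + open intermediate ⇌ catalyst intermediate (K = 1400 /M, k = 9700 /M/s)
    substrate + free catalyst ⇌ free catalyst + open intermediate (K = 2.80, k = 22.0 /M/s)
    substrate + target → side product (k = 2.50 /M/s)
    reagent + catalyst intermediate → second catalyst + target (k = 4.90 /M/s)

The half-life of target by the step to side product alone, with substrate as charged, is 0.092 min, which is shorter than the 80 min of the run. At 10.9 min the flask made target 1.07 times as fast as it used it up. The reagent half-life put reagent at 87.1 % after 8.00 min, and the flask held 86.2 %. A neighbouring flask with 0.600 equiv of reagent still held 2.5 % substrate at 80 min, which is twice the half-life, so I reckoned 25.0 % of its reagent left, and it held 24 %.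

(The earlier runs and the new flask are simulated with made-up constants; noise was put on by code.)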